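The vessel is closed, stirred and held at constant volume and temperature, so the readings can be balanced directly against the charges.

| flask | substrate | coupling partner | free catalyst | remark | time |
|---|---|---|---|---|---|
| dusk | 0.060 M | 0.40 equiv | 7.1 mol% | run made earlier |  |
| dawn | 0.060 M | 0.90 equiv | 7.1 mol% | run made earlier |  |
| flask | 0.060 M | 0.600 equiv | 7.1 mol% |  | 1.5 h |

- dusk (time / min: substrate / %, target / %, isomer of the product / %): 8.00: 64.2, 11.5, 24.8; 20.0: 64.0, 11.4, 25.0; 50.0: 64.1, 11.3, 24.6; 120: 63.5, 12.4, 25.3
- dawn (time / min: substrate / %, target / %, isomer of the product / %): 25.0: 26.1, 24.0, 48.5; 50.0: 27.1, 23.3, 49.9; 80.0: 26.3, 23.6, 49.6; 120: 27.0, 23.7, 49.5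

(standard deviation of a reading: 0.5 percentage points)

- the reaction counts as stopped when no species that holds the substrate changes by six tenths of a point or more over the second half of the time

- the state of affairs at 1.5 h: stopped, and by what, or still going (all of the substrate has reacted / forward and back rates have come level / no working catalyst is left / the coupling partner has run out first / it is still moving)
- how much of the substrate has reacted by 1.5 h
- how much target there is at 1.5 h, in percent of the substrate charged
- how much isomer of the product there is at 1.5 h, in percent of the substrate charged

Both earlier runs are flat within the scatter from their first reading. The dusk run already shows its plateau at 8.00 min, far earlier than the 1.5 h asked for, so I expect this flask to be at rest by then. On the mean readings the dawn run holds 26.6% substrate, 73.0% products and 17.0% coupling partner, all in percent of the substrate charged. Both reagents remain in the dawn run, which suggests a balance rather than exhaustion.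

If the forward rate goes as [substrate][coupling partner] and the back rate as the products, level rates keep one number constant: the mass-action quotient K, ([target]+[isomer of the product])/([substrate][coupling partner]). The dawn run reads 269 L mol⁻¹. The dusk run reads 278 L mol⁻¹, close to the dawn reading. I carry the dawn value, because the dawn remainder of coupling partner, 17.0%, is larger than the dusk remainder of 3.43%. Target makes up 32.4% of the dawn products.

Let x be the fraction reacted, e the equivalents of coupling partner and c the starting concentration. Then Kc = x/((1−x)(e−x)), a quadratic in closed form. Its smaller root for this flask is 53.0%, below the 0.600 equiv of the coupling partner, the limiting reagent. I therefore reckon 17.2% target and 35.8% isomer of the product.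

The forecast, judging that “this looks like an equilibrium”, says: forward and back rates have come level, with 53% reacted, 17% target and 36% isomer of the product. The flask gives the same end, forward and back rates have come level, with 53.0% reacted, 17.1% target and 35.9% isomer of the product.

    free catalyst → spent catalyst (k = 1.50 × 10⁻⁵ s⁻¹)
    target + free catalyst ⇌ isomer of the product + free catalyst, rate k2*[free catalyst]*[target] forward; the back reaction follows from the equilibrium constant (K = 2.10, k = 25.0 L mol⁻¹ s⁻¹)
    substrate + coupling partner + free catalyst ⇌ target + free catalyst, rate k3*[substrate]*[coupling partner]*[free catalyst] forward; the back reaction follows from the equilibrium constant (K = 86.0 L mol⁻¹, k = 2100 L² mol⁻² s⁻¹)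

This flask has come to rest: substrate stands at 47.0% after 0.150 h and at 47.0% after 15.0 h. Ten times the time leaves 53.0% reacted, 17.1% target and 35.9% isomer of the product. Free catalyst still falls, from 92.2% of its charge at 1.50 h to 44.5% at 15.0 h, without moving the conversion. The reckoning would fail in a run with the loss of target to isomer of the product struck out, both ways, which gives 44.5% reacted.

For the neighbour at 0.024 M of substrate, with the same equivalents and time, K gives 46.5% reacted, 15.1% target and 31.4% isomer of the product. That flask gives 46.4%, 15.0% and 31.5%.

The readings come from a simulation from invented constants, and the scatter is random.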